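## Retrosynthetic overview

1. The carbocycle and its side-chain-bearing stereocentre come intact from (R)-carvone 1; the ester C–O bond is cut to 1 + tiglic acid 2 (oxidative α'-acyloxylation gives trans-acyloxy enone 3).
2. Isopropenyl CH3 to C–O: 3 → allylic chloride 4 → allylic hydroperoxide 5.
3. Key disconnection (C–O): both oxirane C–O bonds and the side-chain C–O of alcohol 6 (oxidised in the same flask to enal 7) are traced to the single O–O group of 5, delivered intramolecularly to the enone face cis to the side chain.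
4. Side-chain C–C bond: alkyne 8 → stannane 9 → E-vinyl iodide 10; 7 + 10 → carbinol 11 → dienone 12 (target).
5. Ring order: the six-membered ring is preformed in 1; the oxirane (step 4) is the only ring that is made.

Assumption: the ester in the SMILES is the (E)-2-methylbut-2-enoate (tiglate) and all four ring stereocentres are S (oxirane cis to the side chain, ester trans to it); bicyclic names use 7-oxabicyclo[4.1.0]heptane locants (C1 = oxirane carbon bearing CH3, C2 = ketone, C3 = ester carbon, C4 = side-chain carbon, C6 = oxirane CH).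

## Route

Step 1
Reactants: 1 (R)-(−)-carvone, (5R)-2-methyl-5-(prop-1-en-2-yl)cyclohex-2-en-1-one; 2 tiglic acid, (2E)-2-methylbut-2-enoic acid
Product: 3 (1S,6S)-3-methyl-2-oxo-6-(prop-1-en-2-yl)cyclohex-3-en-1-yl (2E)-2-methylbut-2-enoate (ester trans to the isopropenyl group)
Conditions: Mn(OAc)3·2H2O (3 equiv), 2 (10 equiv), benzene, reflux, Dean–Stark; then 1, reflux
Reagents that add atoms: none
Why: Mn(OAc)3-mediated oxidative α'-acyloxylation of an enone (trivalent-manganese enolate, carboxylate transfer after acetate/tiglate ligand exchange) forms the C–O bond at the only enolisable α' position; the carboxylate is delivered anti to the adjacent isopropenyl group and the centre is epimerisable, so the trans (1S) ester is both the kinetic and the thermodynamic product.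

Step 2
Reactants: 3 (1S,6S)-3-methyl-2-oxo-6-(prop-1-en-2-yl)cyclohex-3-en-1-yl (2E)-2-methylbut-2-enoate
Product: 4 (1S,6S)-6-(3-chloroprop-1-en-2-yl)-3-methyl-2-oxocyclohex-3-en-1-yl (2E)-2-methylbut-2-enoate
Conditions: Ca(OCl)2 (0.7 equiv), CO2 (dry ice), CH2Cl2/H2O, 0 °C
Reagents that add atoms: calcium hypochlorite, [Ca+2].[O-]Cl.[O-]Cl
Why: Ene-type allylic chlorination with HOCl (generated from Ca(OCl)2 and CO2) is electrophilic and attacks only the electron-rich 1,1-disubstituted alkene, as it does on carvone itself, leaving the enone and the tiglate untouched; no stereocentre is involved.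

Step 3
Reactants: 4 (1S,6S)-6-(3-chloroprop-1-en-2-yl)-3-methyl-2-oxocyclohex-3-en-1-yl (2E)-2-methylbut-2-enoate
Product: 5 (1S,6S)-6-(3-hydroperoxyprop-1-en-2-yl)-3-methyl-2-oxocyclohex-3-en-1-yl (2E)-2-methylbut-2-enoate
Conditions: AgOCOCF3 (1.5 equiv), H2O2 (anhydrous, 3 M in Et2O, 10 equiv), Et2O, 0 °C → rt, dark
Reagents that add atoms: hydrogen peroxide, OO
Why: Silver-assisted perhydrolysis of an allylic halide: the silver salt pulls off chloride and H2O2 captures the symmetric 2-substituted allyl cation (either terminus gives the same product), while neutral H2O2 does not epoxidise the enone; no stereocentre is involved.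

Step 4
Reactants: 5 (1S,6S)-6-(3-hydroperoxyprop-1-en-2-yl)-3-methyl-2-oxocyclohex-3-en-1-yl (2E)-2-methylbut-2-enoate
Product: 7 (1S,3S,4S,6S)-1-methyl-2-oxo-4-(3-oxoprop-1-en-2-yl)-7-oxabicyclo[4.1.0]heptan-3-yl (2E)-2-methylbut-2-enoate, via epoxy allylic alcohol 6 (not isolated)
Conditions: DBU (0.2 equiv), CH2Cl2 (0.005 M), −20 °C → rt; then activated MnO2 (20 equiv), rt
Reagents that add atoms: none
Why: Proposed new method: a tether-directed intramolecular Weitz–Scheffer epoxidation in which DBU deprotonates the side-chain hydroperoxide, whose anion can reach the enone β-carbon only from the face carrying the side chain (side chain axial, axial seven-membered peroxy-Michael addition bridging the 1,3-diaxial positions); the resulting enolate then attacks the ring-bound peroxide oxygen in a 3-exo displacement with the O–O bond pointing away from it, expelling the side-chain alkoxide, so one O–O unit gives the oxirane cis to the side chain (1S and 6S, the opposite of the trans oxirane from intermolecular alkaline H2O2) plus allylic alcohol 6, which MnO2 oxidises in the same flask to enal 7; high dilution suppresses bimolecular oxygen transfer, and the closest known reaction types are the t-BuOOH/DBU Weitz–Scheffer epoxidation, intramolecular peroxy-Michael additions of hydroperoxides to enones, and the Ti(OiPr)4-mediated oxygen transfer of allylic hydroperoxides to epoxy alcohols.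

Step 5
Reactants: 8 2-methylbut-3-yn-2-ol
Product: 10 (3E)-4-iodo-2-methylbut-3-en-2-ol, via alkenylstannane 9 (not isolated)
Conditions: Bu3SnH (1.1 equiv), PdCl2(PPh3)2 (1 mol %), THF, 0 °C → rt; then I2 (1.2 equiv), 0 °C
Reagents that add atoms: iodine, [I][I]
Why: Pd-catalysed syn hydrostannation of the hindered tertiary propargylic alcohol puts tin on the terminal carbon (E), and iododestannylation occurs with retention to give the E-vinyl iodide.

Step 6
Reactants: 7 (1S,3S,4S,6S)-1-methyl-2-oxo-4-(3-oxoprop-1-en-2-yl)-7-oxabicyclo[4.1.0]heptan-3-yl (2E)-2-methylbut-2-enoate; 10 (3E)-4-iodo-2-methylbut-3-en-2-ol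
Product: 11 (1S,3S,4S,6S)-4-[(4E)-3,6-dihydroxy-6-methylhepta-1,4-dien-2-yl]-1-methyl-2-oxo-7-oxabicyclo[4.1.0]heptan-3-yl (2E)-2-methylbut-2-enoate (both epimers at the new side-chain carbinol)
Conditions: 10 (2 equiv), CrCl2 (4 equiv), NiCl2 (1 mol %), degassed DMF, rt; aqueous work-up
Reagents that add atoms: none
Why: Nozaki–Hiyama–Kishi coupling: the alkenylchromium reagent formed from 10 adds 1,2 to the aldehyde only (ketone, ester, oxirane and free tertiary OH tolerated) with retention of the E geometry; the new carbinol centre is formed unselectively and is erased in step 7.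

Step 7
Reactants: 11 (1S,3S,4S,6S)-4-[(4E)-3,6-dihydroxy-6-methylhepta-1,4-dien-2-yl]-1-methyl-2-oxo-7-oxabicyclo[4.1.0]heptan-3-yl (2E)-2-methylbut-2-enoate
Product: 12 (1S,3S,4S,6S)-4-[(4E)-6-hydroxy-6-methyl-3-oxohepta-1,4-dien-2-yl]-1-methyl-2-oxo-7-oxabicyclo[4.1.0]heptan-3-yl (2E)-2-methylbut-2-enoate (target)
Conditions: activated MnO2 (20 equiv), CH2Cl2, rt
Reagents that add atoms: none
Why: MnO2 oxidation is selective for the doubly allylic secondary alcohol and gives the cross-conjugated dienone under neutral conditions, so the tertiary alcohol, the oxirane, the tiglate and the epimerisable ester-bearing centre are untouched.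

## Compound list

1 | (R)-(−)-carvone, (5R)-2-methyl-5-(prop-1-en-2-yl)cyclohex-2-en-1-one | C=C(C)[C@@H]1CC=C(C)C(=O)C1 | starting material
2 | tiglic acid, (2E)-2-methylbut-2-enoic acid | O=C(O)/C(C)=C/C | starting material
3 | (1S,6S)-3-methyl-2-oxo-6-(prop-1-en-2-yl)cyclohex-3-en-1-yl (2E)-2-methylbut-2-enoate | C=C(C)[C@@H]1CC=C(C)C(=O)[C@H]1OC(=O)/C(C)=C/C | intermediate
4 | (1S,6S)-6-(3-chloroprop-1-en-2-yl)-3-methyl-2-oxocyclohex-3-en-1-yl (2E)-2-methylbut-2-enoate | C=C(CCl)[C@@H]1CC=C(C)C(=O)[C@H]1OC(=O)/C(C)=C/C | intermediate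
5 | (1S,6S)-6-(3-hydroperoxyprop-1-en-2-yl)-3-methyl-2-oxocyclohex-3-en-1-yl (2E)-2-methylbut-2-enoate | C=C(COO)[C@@H]1CC=C(C)C(=O)[C@H]1OC(=O)/C(C)=C/C | intermediate
6 | (1S,3S,4S,6S)-4-(3-hydroxyprop-1-en-2-yl)-1-methyl-2-oxo-7-oxabicyclo[4.1.0]heptan-3-yl (2E)-2-methylbut-2-enoate | C=C(CO)[C@@H]1C[C@@H]2O[C@]2(C)C(=O)[C@H]1OC(=O)/C(C)=C/C | intermediate (not isolated)
7 | (1S,3S,4S,6S)-1-methyl-2-oxo-4-(3-oxoprop-1-en-2-yl)-7-oxabicyclo[4.1.0]heptan-3-yl (2E)-2-methylbut-2-enoate | C=C(C=O)[C@@H]1C[C@@H]2O[C@]2(C)C(=O)[C@H]1OC(=O)/C(C)=C/C | intermediate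
8 | 2-methylbut-3-yn-2-ol | C#CC(C)(C)O | starting material
9 | (3E)-2-methyl-4-(tributylstannyl)but-3-en-2-ol | CCCC[Sn](CCCC)(CCCC)/C=C/C(C)(C)O | intermediate (not isolated)
10 | (3E)-4-iodo-2-methylbut-3-en-2-ol | CC(C)(O)/C=C/I | intermediate
11 | (1S,3S,4S,6S)-4-[(4E)-3,6-dihydroxy-6-methylhepta-1,4-dien-2-yl]-1-methyl-2-oxo-7-oxabicyclo[4.1.0]heptan-3-yl (2E)-2-methylbut-2-enoate | C=C(C(O)/C=C/C(C)(C)O)[C@@H]1C[C@@H]2O[C@]2(C)C(=O)[C@H]1OC(=O)/C(C)=C/C | intermediate
12 | (1S,3S,4S,6S)-4-[(4E)-6-hydroxy-6-methyl-3-oxohepta-1,4-dien-2-yl]-1-methyl-2-oxo-7-oxabicyclo[4.1.0]heptan-3-yl (2E)-2-methylbut-2-enoate | C=C(C(=O)/C=C/C(C)(C)O)[C@@H]1C[C@@H]2O[C@]2(C)C(=O)[C@H]1OC(=O)/C(C)=C/C | target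

## Step count and risks

Total step count: 7 (six on the main line plus one for the vinyl iodide).
Longest linear sequence: 6 steps (1 → 3 → 4 → 5 → 7 → 11 → 12).

Three steps most likely to fail:

**Step 4 (the proposed new step).** Risks are bimolecular oxygen transfer (trans oxirane), base-induced dehydration of the primary hydroperoxide to an enal without epoxidation, and a peroxy-Michael adduct that does not collapse. The fallback uses known chemistry, sets out from 4 and comes back at 7, replacing steps 3 and 4. Luche reduction of 4 (NaBH4, CeCl3·7H2O, MeOH, −78 °C, axial hydride delivery) gives the allylic alcohol (1S,2S,6S)-6-(3-chloroprop-1-en-2-yl)-2-hydroxy-3-methylcyclohex-3-en-1-yl (2E)-2-methylbut-2-enoate F1, whose hydroxyl is cis to the side chain. Hydroxyl-directed epoxidation (VO(acac)2 cat., t-BuOOH, toluene, 0 °C) puts the oxirane on that same face and gives the epoxy alcohol (1R,2R,3S,4S,6S)-4-(3-chloroprop-1-en-2-yl)-2-hydroxy-1-methyl-7-oxabicyclo[4.1.0]heptan-3-yl (2E)-2-methylbut-2-enoate F2. Dess–Martin oxidation restores the ketone as the chloro epoxy ketone (1S,3S,4S,6S)-4-(3-chloroprop-1-en-2-yl)-1-methyl-2-oxo-7-oxabicyclo[4.1.0]heptan-3-yl (2E)-2-methylbut-2-enoate F3. Oxidation of the allylic chloride with N-methylmorpholine N-oxide (MeCN, rt) then gives enal 7.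

**Step 3.** Risks are sluggish silver-assisted ionisation of a chloride, capture by trifluoroacetate, and acid-promoted decomposition of the allylic hydroperoxide. The fallback sets out from 4 and comes back at 5. It replaces ionisation by an SN2 reaction with a masked peroxide: the reagent 2-methoxyprop-2-yl hydroperoxide F4 (made by ozonolysis of 2,3-dimethylbut-2-ene in methanol) is alkylated by 4 (Cs2CO3, DMF, 0 °C). This gives the peroxyketal (1S,6S)-6-{3-[(2-methoxypropan-2-yl)peroxy]prop-1-en-2-yl}-3-methyl-2-oxocyclohex-3-en-1-yl (2E)-2-methylbut-2-enoate F5, and AcOH/THF/H2O at rt unmasks hydroperoxide 5.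

**Step 6.** The risk is that divalent chromium in excess reduces the α-acyloxy ketone or the α,β-epoxy ketone before or after coupling. The fallback sets out from 7 and comes back at 12; it avoids low-valent chromium and also makes step 7 unnecessary. Pinnick oxidation of 7 (NaClO2, NaH2PO4, 2-methylbut-2-ene, t-BuOH/H2O) gives the acrylic acid 2-[(1S,3S,4S,6S)-1-methyl-3-{[(2E)-2-methylbut-2-enoyl]oxy}-2-oxo-7-oxabicyclo[4.1.0]heptan-4-yl]prop-2-enoic acid F6. The neutral reagent 1-chloro-N,N,2-trimethylprop-1-en-1-amine (CH2Cl2, 0 °C) converts it into the acid chloride 2-[(1S,3S,4S,6S)-1-methyl-3-{[(2E)-2-methylbut-2-enoyl]oxy}-2-oxo-7-oxabicyclo[4.1.0]heptan-4-yl]prop-2-enoyl chloride F7. Stille acylation of F7 with stannane 9 (isolated before the iodine quench of step 5; PdCl2(PPh3)2 cat., toluene, 60 °C) gives dienone 12 directly.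

Further compounds
F1 | step 4 | (1S,2S,6S)-6-(3-chloroprop-1-en-2-yl)-2-hydroxy-3-methylcyclohex-3-en-1-yl (2E)-2-methylbut-2-enoate | C=C(CCl)[C@@H]1CC=C(C)[C@H](O)[C@H]1OC(=O)/C(C)=C/C
F2 | step 4 | (1R,2R,3S,4S,6S)-4-(3-chloroprop-1-en-2-yl)-2-hydroxy-1-methyl-7-oxabicyclo[4.1.0]heptan-3-yl (2E)-2-methylbut-2-enoate | C=C(CCl)[C@@H]1C[C@@H]2O[C@]2(C)[C@H](O)[C@H]1OC(=O)/C(C)=C/C
F3 | step 4 | (1S,3S,4S,6S)-4-(3-chloroprop-1-en-2-yl)-1-methyl-2-oxo-7-oxabicyclo[4.1.0]heptan-3-yl (2E)-2-methylbut-2-enoate | C=C(CCl)[C@@H]1C[C@@H]2O[C@]2(C)C(=O)[C@H]1OC(=O)/C(C)=C/C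
F4 | step 3 | 2-methoxyprop-2-yl hydroperoxide | COC(C)(C)OO
F5 | step 3 | (1S,6S)-6-{3-[(2-methoxypropan-2-yl)peroxy]prop-1-en-2-yl}-3-methyl-2-oxocyclohex-3-en-1-yl (2E)-2-methylbut-2-enoate | C=C(COOC(C)(C)OC)[C@@H]1CC=C(C)C(=O)[C@H]1OC(=O)/C(C)=C/C
F6 | step 6 | 2-[(1S,3S,4S,6S)-1-methyl-3-{[(2E)-2-methylbut-2-enoyl]oxy}-2-oxo-7-oxabicyclo[4.1.0]heptan-4-yl]prop-2-enoic acid | C=C(C(=O)O)[C@@H]1C[C@@H]2O[C@]2(C)C(=O)[C@H]1OC(=O)/C(C)=C/C
F7 | step 6 | 2-[(1S,3S,4S,6S)-1-methyl-3-{[(2E)-2-methylbut-2-enoyl]oxy}-2-oxo-7-oxabicyclo[4.1.0]heptan-4-yl]prop-2-enoyl chloride | C=C(C(=O)Cl)[C@@H]1C[C@@H]2O[C@]2(C)C(=O)[C@H]1OC(=O)/C(C)=C/C
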